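**Retrosynthetic overview**

1. Target ⇐ lipase resolution of the racemic C4 acetate. C2=C3 and the C4 hydroxyl ⇐ base opening of a β,γ-epoxy ketone, itself from hydroxyl-directed epoxidation of a 5-alkyl-5-hydroxycyclohex-3-enone, so the C4 oxygen is delivered cis to the C5 hydroxyl.
2. That enone ⇐ SmI2 cleavage of the C2–O bond of a 7-oxabicyclo[2.2.1]hept-5-en-2-one, whose oxygen bridge becomes the C5 hydroxyl.
3. Key disconnection: C2–C3 and C4–C5 together, by Diels–Alder reaction of a 2-alkyl-4-silyloxyfuran with phenyl vinyl sulfoxide (C3–C4, an acetylene equivalent); loss of sulfenic acid then gives C3=C4.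
4. Enabling feature: the tertiary oxygen on C5 and carbon C2 stand 1,4 across the six-membered ring, joined on one side by C6 and the carbonyl carbon C1. O, C5, C6, C1 and C2 can therefore be the five ring atoms of a furan carrying the C1 oxygen as a silyl ether and the C17 chain on C5.
5. Furan ⇐ 5-alkylfuran-3(2H)-one ⇐ 1-silyloxy-2,4-dione ⇐ oleic acid (carboxyl carbon = C5, its Z-alkene = the chain alkene), MeLi and a silyloxyacetate. Ring order: the temporary furan (step 3), then the carbocycle (step 5), the only ring of the target.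

Key step: step 5

Remark: every chiral compound from the cycloaddition up to the acetate of step 8 is racemic and is written with the SMILES of the enantiomer that leads to the target; the enantiomers are parted in step 9, so at most half of the material is carried through.

**Route**

Step 1
Reactants: 1 oleic acid
Product: 2 (10Z)-nonadec-10-en-2-one
Conditions: MeLi (2.2 equiv), Et2O, 0 °C to rt; inverse quench into aq. NH4Cl
Reagents that add atoms: methyllithium, [Li]C
Why: Ketone synthesis from a carboxylic acid with an organolithium reagent: the lithium carboxylate takes up one further MeLi and the geminal dilithium alkoxide should survive until the quench, so no tertiary alcohol should form and the Z-alkene is carried in unchanged.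

Step 2
Reactants: 2 (10Z)-nonadec-10-en-2-one, 3 ethyl 2-[(tert-butyldimethylsilyl)oxy]acetate
Product: 4 (12Z)-1-[(tert-butyldimethylsilyl)oxy]henicos-12-ene-2,4-dione
Conditions: LiN(SiMe3)2 (2.1 equiv), THF, −78 °C; then 3, −78 to 0 °C; aq. NH4Cl
Reagents that add atoms: none
Why: Crossed Claisen condensation: the bulky amide base should deprotonate the methyl group of 2 under kinetic control, the enolate is acylated by the activated α-silyloxy ester 3, and the second equivalent of base holds the β-diketone as its enolate.

Step 3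
Reactants: 4 (12Z)-1-[(tert-butyldimethylsilyl)oxy]henicos-12-ene-2,4-dione
Product: 6 5-[(8Z)-heptadec-8-en-1-yl]furan-3(2H)-one, via hydroxy diketone 5 (not isolated)
Conditions: 1 M HCl, THF, rt
Reagents that add atoms: none
Why: Acid cleaves the silyl ether and the freed primary alcohol of 5 adds to the C4 carbonyl and loses water, the classical acid cyclodehydration of 1-hydroxy-2,4-diketones to furan-3(2H)-ones.

Step 4
Reactants: 6 5-[(8Z)-heptadec-8-en-1-yl]furan-3(2H)-one
Product: 7 tert-butyl({5-[(8Z)-heptadec-8-en-1-yl]furan-3-yl}oxy)dimethylsilane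
Conditions: TBSOTf, Et3N, CH2Cl2, 0 °C
Reagents that add atoms: tert-butyldimethylsilyl trifluoromethanesulfonate, CC(C)(C)[Si](C)(C)OS(=O)(=O)C(F)(F)F
Why: O-Silylation of the enolised furanone (soft enolisation with silyl triflate and amine) should go to completion because it creates the aromatic furan, giving the electron-rich 3-silyloxyfuran diene.

Step 5
Reactants: 7 tert-butyl({5-[(8Z)-heptadec-8-en-1-yl]furan-3-yl}oxy)dimethylsilane, 8 phenyl vinyl sulfoxide
Product: 11 rac-(1S,4S)-4-[(8Z)-heptadec-8-en-1-yl]-7-oxabicyclo[2.2.1]hept-5-en-2-one, via sulfoxide cycloadduct 9 (not isolated), via silyl dienol ether 10 (not isolated)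
Conditions: 8 (2 equiv), NaHCO3 (solid), PhMe, 110 °C; then Bu4NF/AcOH (1:1), THF, −20 °C
Reagents that add atoms: none
Why: A thermal normal-demand Diels–Alder reaction between the 3-silyloxyfuran 7 (diene carbons C2, C1, C6 and C5 of the later ring, bridged by the furan oxygen) and the vinyl sulfoxide 8 should give 9, which loses benzenesulfenic acid by thermal syn elimination (Ei) at the same temperature to give 10, and buffered fluoride then turns the silyl enol ether into ketone 11. The closest known reaction type is the use of aryl vinyl sulfoxides as acetylene equivalents in Diels–Alder reactions, together with the cycloadditions of 3-alkoxy- and 3-silyloxyfurans; the elimination takes the adduct out of the reversible furan cycloaddition equilibrium. The carbocycle is closed by a concerted suprafacial [4+2] cycloaddition in which C2–C3 and C4–C5 form together, while the oxygen bridge is not closed but carried in from the furan. The new stereocentres C5 and C2 are bridgeheads of a bicyclo[2.2.1] skeleton, so their relative configuration is fixed by the ring system; no chiral element is present, so 11 is racemic, and the sulfur-bearing centre is destroyed again. No regio- or endo/exo selectivity is needed, because in every isomer of 9 the only hydrogens that sulfur can reach lie on the other dienophile carbon (C5 has none and elimination toward C2 would give a bridgehead alkene), so all isomers should converge on the same C3=C4 alkene, and the unactivated chain alkene should not compete. The needed chemoselectivity is survival of the acid-sensitive dienol ether 10, which the solid base and the acetic-acid-buffered fluoride should secure against bridge opening and aromatisation.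

Step 6
Reactants: 11 rac-(1S,4S)-4-[(8Z)-heptadec-8-en-1-yl]-7-oxabicyclo[2.2.1]hept-5-en-2-one
Product: 12 rac-(5S)-5-[(8Z)-heptadec-8-en-1-yl]-5-hydroxycyclohex-3-en-1-one
Conditions: SmI2 (2.2 equiv), THF/MeOH, −78 °C; pH 7 buffer
Reagents that add atoms: none
Why: SmI2 reduction of an α-alkoxy (here also allylic) ketone: electron transfer to the C1 carbonyl is followed by expulsion of the bridging oxygen from C2, and the samarium dienolate should be protonated by MeOH at the α-carbon C2, leaving the deconjugated C3=C4 alkene beside the free tertiary C5 hydroxyl, whose configuration is untouched.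

Step 7
Reactants: 12 rac-(5S)-5-[(8Z)-heptadec-8-en-1-yl]-5-hydroxycyclohex-3-en-1-one
Product: 14 rac-(4R,5S)-5-[(8Z)-heptadec-8-en-1-yl]-4,5-dihydroxycyclohex-2-en-1-one, via epoxy ketone 13 (not isolated)
Conditions: VO(acac)2 (5 mol %), t-BuOOH, CH2Cl2, 0 °C; then Et3N, 0 °C to rt
Reagents that add atoms: tert-butyl hydroperoxide, CC(C)(C)OO
Why: Vanadium-catalysed hydroxyl-directed epoxidation of an allylic alcohol should deliver oxygen to the C3=C4 face syn to the tertiary C5 hydroxyl (setting the C4 oxygen cis to it) and leave the undirected chain alkene alone, and Et3N then opens the β,γ-epoxy ketone 13 by E1cB elimination from C2 to give the γ-hydroxy enone with C2=C3.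

Step 8
Reactants: 14 rac-(4R,5S)-5-[(8Z)-heptadec-8-en-1-yl]-4,5-dihydroxycyclohex-2-en-1-one
Product: 15 rac-(1R,6S)-6-[(8Z)-heptadec-8-en-1-yl]-6-hydroxy-4-oxocyclohex-2-en-1-yl acetate
Conditions: Ac2O, pyridine, DMAP (cat.), CH2Cl2, 0 °C
Reagents that add atoms: acetic anhydride, CC(=O)OC(C)=O
Why: Acylation of an alcohol with an anhydride: only the secondary C4 hydroxyl should react, the tertiary C5 hydroxyl being too hindered, and the weak base at 0 °C should not trigger β-elimination.

Step 9
Reactants: 15 rac-(1R,6S)-6-[(8Z)-heptadec-8-en-1-yl]-6-hydroxy-4-oxocyclohex-2-en-1-yl acetate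
Product: 16 (4R,5S)-5-[(8Z)-heptadec-8-en-1-yl]-4,5-dihydroxycyclohex-2-en-1-one (CNP0223277.1)
Conditions: lipase from Burkholderia cepacia (immobilised), KH2PO4/K2HPO4 buffer pH 7, t-BuOMe, 30 °C, stopped below half conversion; chromatography
Reagents that add atoms: none
Why: Lipase-catalysed kinetic resolution by enantioselective ester hydrolysis: by the empirical size model for lipases the (4R)-acetate (large quaternary C5, medium vinyl C3) should be hydrolysed fast, so below half conversion the (4R,5S)-diol 16 should be released while the (4S,5R)-acetate stays behind and is removed, which selects the absolute configuration of both stereocentres.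

**Compound list**

1 | oleic acid, (9Z)-octadec-9-enoic acid | CCCCCCCC/C=C\CCCCCCCC(=O)O | starting material
2 | (10Z)-nonadec-10-en-2-one | CCCCCCCC/C=C\CCCCCCCC(C)=O | intermediate
3 | ethyl 2-[(tert-butyldimethylsilyl)oxy]acetate | CCOC(=O)CO[Si](C)(C)C(C)(C)C | starting material
4 | (12Z)-1-[(tert-butyldimethylsilyl)oxy]henicos-12-ene-2,4-dione | CCCCCCCC/C=C\CCCCCCCC(=O)CC(=O)CO[Si](C)(C)C(C)(C)C | intermediate
5 | (12Z)-1-hydroxyhenicos-12-ene-2,4-dione (not isolated) | CCCCCCCC/C=C\CCCCCCCC(=O)CC(=O)CO | intermediate
6 | 5-[(8Z)-heptadec-8-en-1-yl]furan-3(2H)-one | CCCCCCCC/C=C\CCCCCCCC1=CC(=O)CO1 | intermediate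
7 | tert-butyl({5-[(8Z)-heptadec-8-en-1-yl]furan-3-yl}oxy)dimethylsilane | CCCCCCCC/C=C\CCCCCCCc1cc(O[Si](C)(C)C(C)(C)C)co1 | intermediate
8 | phenyl vinyl sulfoxide (racemic) | C=CS(=O)c1ccccc1 | starting material
9 | rac-tert-butyl({1-[(8Z)-heptadec-8-en-1-yl]-6-(phenylsulfinyl)-7-oxabicyclo[2.2.1]hept-2-en-3-yl}oxy)dimethylsilane, isomer mixture at C6 and sulfur (not isolated) | CCCCCCCC/C=C\CCCCCCC[C@]1(O2)C=C(O[Si](C)(C)C(C)(C)C)[C@@H]2CC1S(=O)c1ccccc1 | intermediate
10 | rac-tert-butyl({1-[(8Z)-heptadec-8-en-1-yl]-7-oxabicyclo[2.2.1]hepta-2,5-dien-3-yl}oxy)dimethylsilane (not isolated) | CCCCCCCC/C=C\CCCCCCC[C@]1(O2)C=C(O[Si](C)(C)C(C)(C)C)[C@@H]2C=C1 | intermediate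
11 | rac-(1S,4S)-4-[(8Z)-heptadec-8-en-1-yl]-7-oxabicyclo[2.2.1]hept-5-en-2-one | CCCCCCCC/C=C\CCCCCCC[C@]1(O2)CC(=O)[C@@H]2C=C1 | intermediate
12 | rac-(5S)-5-[(8Z)-heptadec-8-en-1-yl]-5-hydroxycyclohex-3-en-1-one | CCCCCCCC/C=C\CCCCCCC[C@]1(O)CC(=O)CC=C1 | intermediate
13 | rac-(1R,5S,6R)-5-[(8Z)-heptadec-8-en-1-yl]-5-hydroxy-7-oxabicyclo[4.1.0]heptan-3-one, epoxide cis to the hydroxyl (not isolated) | CCCCCCCC/C=C\CCCCCCC[C@]1(O)CC(=O)C[C@H]2O[C@@H]12 | intermediate
14 | rac-(4R,5S)-5-[(8Z)-heptadec-8-en-1-yl]-4,5-dihydroxycyclohex-2-en-1-one | CCCCCCCC/C=C\CCCCCCC[C@]1(O)CC(=O)C=C[C@H]1O | intermediate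
15 | rac-(1R,6S)-6-[(8Z)-heptadec-8-en-1-yl]-6-hydroxy-4-oxocyclohex-2-en-1-yl acetate | CCCCCCCC/C=C\CCCCCCC[C@]1(O)CC(=O)C=C[C@H]1OC(C)=O | intermediate
16 | (4R,5S)-5-[(8Z)-heptadec-8-en-1-yl]-4,5-dihydroxycyclohex-2-en-1-one | CCCCCCCC/C=C\CCCCCCC[C@]1(O)CC(=O)C=C[C@H]1O | target

**Step count and risks**

Total step count: 9. Longest linear sequence: 9 steps (1 to 16).

Steps most likely to fail:

Step 5. The cycloaddition may be too slow at a temperature the silyloxyfuran tolerates, or the oxygen bridge may open with aromatisation during the elimination or the desilylation. Fallback: starting from 7, the cycloaddition is run at room temperature with the far more reactive acetylene equivalent (E)-1,2-bis(phenylsulfonyl)ethene in CH2Cl2. This should give rac-tert-butyl({1-[(8Z)-heptadec-8-en-1-yl]-5,6-bis(phenylsulfonyl)-7-oxabicyclo[2.2.1]hept-2-en-3-yl}oxy)dimethylsilane F1. Reductive elimination of both sulfonyl groups with sodium amalgam Na(Hg) and NaH2PO4 in MeOH/THF at −20 °C should give 10, which is desilylated with buffered fluoride as in step 5, and the route is rejoined at 11.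

Step 6. The C3=C4 double bond may migrate into conjugation before it can be epoxidised, the samarium aldolate may open by retro-aldol cleavage, or the ketone may be over-reduced. Fallback: starting from 7, both oxygens are brought in by the dienophile. Diels–Alder reaction with vinylene carbonate (1,3-dioxol-2-one, neat, 100–120 °C) should give, after separation from the endo isomer, rac-exo-5-[(tert-butyldimethylsilyl)oxy]-7-[(8Z)-heptadec-8-en-1-yl]-3a,4,7,7a-tetrahydro-4,7-epoxy-1,3-benzodioxol-2-one F2. Buffered fluoride (Bu4NF/AcOH) should then give the ketone rac-exo-7-[(8Z)-heptadec-8-en-1-yl]hexahydro-4,7-epoxy-1,3-benzodioxole-2,5-dione F3. With SmI2 (THF/MeOH, −78 °C) the samarium enolate formed by cleavage of the C2–O bridge bond should expel the carbonate oxygen on C3 directly (E1cB) and lose CO2. No deconjugated enone has to survive and no epoxidation is needed; the route is rejoined at 14.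

Step 9. The enzyme may discriminate the enantiomers poorly or fail to turn over an acetate that sits next to a quaternary carbon. Fallback: starting from 14, the secondary hydroxyl is esterified with (S)-2-methoxy-2-phenylacetic acid (DCC, DMAP, CH2Cl2) and the two diastereomeric esters are separated by chromatography. The ester (1R,6S)-6-[(8Z)-heptadec-8-en-1-yl]-6-hydroxy-4-oxocyclohex-2-en-1-yl (2S)-2-methoxy-2-phenylacetate F4 is then cleaved with K2CO3 in MeOH at 0 °C, and the route is rejoined at 16.

Further compounds
F1 | step 5 | rac-tert-butyl({1-[(8Z)-heptadec-8-en-1-yl]-5,6-bis(phenylsulfonyl)-7-oxabicyclo[2.2.1]hept-2-en-3-yl}oxy)dimethylsilane, sulfonyl groups trans | CCCCCCCC/C=C\CCCCCCC[C@]1(O2)C=C(O[Si](C)(C)C(C)(C)C)[C@@H]2C(S(=O)(=O)c2ccccc2)C1S(=O)(=O)c1ccccc1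
F2 | step 6 | rac-exo-5-[(tert-butyldimethylsilyl)oxy]-7-[(8Z)-heptadec-8-en-1-yl]-3a,4,7,7a-tetrahydro-4,7-epoxy-1,3-benzodioxol-2-one | CCCCCCCC/C=C\CCCCCCC[C@]1(O2)C=C(O[Si](C)(C)C(C)(C)C)[C@@H]2[C@H]3OC(=O)O[C@H]31
F3 | step 6 | rac-exo-7-[(8Z)-heptadec-8-en-1-yl]hexahydro-4,7-epoxy-1,3-benzodioxole-2,5-dione | CCCCCCCC/C=C\CCCCCCC[C@]1(O2)CC(=O)[C@@H]2[C@H]3OC(=O)O[C@H]31
F4 | step 9 | (1R,6S)-6-[(8Z)-heptadec-8-en-1-yl]-6-hydroxy-4-oxocyclohex-2-en-1-yl (2S)-2-methoxy-2-phenylacetate | CCCCCCCC/C=C\CCCCCCC[C@]1(O)CC(=O)C=C[C@H]1OC(=O)[C@@H](OC)c1ccccc1
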